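## Analysis of the target

Target 18 is built from two fully substituted six-membered rings joined by a single methylene carbon. Ring A is a 6-ethyl-4-hydroxy-5-methylpyran-2-one attached through C3. Ring B is a 2,4,6-trihydroxyphenyl ring whose carbons C1', C3' and C5' carry the bridging CH2, a 3-methylbut-2-enyl group and a 2-methylbutanoyl group. The only stereocentre is the α-carbon of the acyl group; the descriptor in the SMILES corresponds to (S), and because it lies next to an aryl ketone it can be lost by enolisation under strong base or hot Lewis acid. The sensitive groups are the prenyl alkene (saturated by hydrogenation, cyclised by acid onto a flanking hydroxyl), the electron-rich phenols (oxidation, competition between O- and C-reactivity), the lactone, and the methylene bridge between two enolic rings, which can fragment under forcing acid or base. The difficulty lies in placing three different carbon substituents on ring B, in assembling a pyranone with no free position, and in keeping the α-stereocentre intact to the end. The strategy rests on ring A: C3 bears the CH2 and C4 the hydroxyl, so C2, C3 and the bridge carbon are the carboxyl, α- and β-carbons of a 3-arylpropanoic acid, while C4, C5, C6 and O1 are the ester carbon, C2, C3 and enol oxygen of a 2-methyl-3-oxopentanoate. The C3–C4 bond is then a Claisen bond between an ester enolate and an ester carbonyl, and ring B without acyl and prenyl groups is symmetric about the C1'–C4' axis, which removes every regiochemical question until the last step.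

## Retrosynthetic reasoning

The bond between C3' of ring B and the prenyl CH2 is cut first, leading back to ketone 17. The alkene would not survive the hydrogenolysis that removes the protecting groups, and under the Lewis acid of the acylation it would cyclise onto a neighbouring hydroxyl, so this bond has to be made last. The forward reaction must alkylate carbon and not oxygen; in 17, C3' is the only ring carbon that still bears hydrogen.

Next the aryl–carbonyl bond at C5' is cut, giving tetraol 14 and acid chloride 16, which comes from acid 15 with its configuration unchanged. Making this bond after ring A exists means the stereocentre never meets the strong base of the ring closure. In 14 the carbons C3' and C5' are equivalent and the pyranone has no unsubstituted carbon, so only one mono-ketone can form. The forward reaction has to form the ketone without enolising it.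

Tetraol 14 is traced to its tribenzyl ether 13. Benzyl ethers tolerate hydride donors, enolates and amide bases and are removed under neutral reductive conditions. They must be removed before the prenyl group is present, which fixes the order of the last three steps.

Ring A of 13 is opened between C3 and C4, which leads to enol ester 11. A cut at O1–C2 or C4–C5 would require a tricarbonyl chain or a doubly activated malonyl unit carrying the arylmethyl group, and attaching the arylmethyl group to a finished pyranone invites double addition. The C3–C4 cut leaves O1 already bonded to both C2 and C6, and it reduces the ring to an ester enolate and an ester carbonyl held in a six-atom array by the Z double bond. One ring and the last skeletal bond of ring A are gained. The forward reaction needs the enolate carbon to attack the ester carbonyl faster than the acyl–oxygen bond fragments.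

The acyl–oxygen bond of 11 is cut to give keto ester 9, used as its sodium enolate 10, and acid chloride 8. The forward reaction must acylate on oxygen and must give the Z isomer; chelation of the metal between the enolate oxygen and the ester carbonyl serves both ends.

Acid chloride 8 comes from acid 7, and 7 from the alkylated Meldrum's acid 5 by loss of one carboxyl carbon. Compound 5 is cut between the benzylic carbon and the α-carbon, giving aldehyde 2 and Meldrum's acid 3 through the alkylidene 4. Compound 3 supplies the two-carbon acid unit, and 4 can be reduced by hydride transfer, which leaves the benzyl ethers alone where catalytic hydrogenation of a cinnamate would not. Aldehyde 2 is the tribenzyl ether of commercial aldehyde 1.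

## Alternatives that were turned down

Alternative 1: The C5'–acyl bond and the neighbouring C6'–O bond of ring B are traced to an aryne and acid 15. In the forward step fluoride induces 1,2-elimination of the silyl triflate A2. The carboxylate of 15 adds through oxygen to the aryne carbon remote from the adjacent methoxy group, and the aryl anion formed next to that methoxy group attacks the new ester carbonyl, so the acyl group moves from oxygen to carbon and gives ketone A1.
- For: the chiral acyl group is attached without a Lewis acid and without an acid chloride, the methoxy group fixes the regiochemistry, and two bonds form in one step.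
- Against: A1 contains only ring B and its acyl group. Ring A, the bridge and the prenyl group are still missing, and the bridge would have to be made by joining two different enolic nucleophiles through a one-carbon electrophile, which tends to give symmetric dimers. Two methyl ethers must later be cleaved by a strong Lewis acid in the presence of the stereocentre. A2 itself needs several steps, and the aryne reaction runs hot in a basic medium in which both the intermediate aryl ester and A1 have an enolisable α-hydrogen.
- Comparison: on how gently the stereocentre meets ring B this alternative is as good as the chosen route or better. The chosen route offers in exchange a bridge carbon and a pyranone that are assembled together from cheap components, a ring B bought with all three oxygens in place, and protecting groups that leave under neutral conditions.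

Alternative 2: Three carbon–carbon bonds of ring B are cut, so that the benzene ring arises from the four-carbon cyclobutenone A4 and the two-carbon siloxyalkyne A5. On heating, A4 ring-opens to a ketene that adds [2+2] to A5, with the prenyl-bearing alkyne carbon bonding to the ketene carbonyl carbon. A second ring opening and a six-electron electrocyclisation then give phenol A3 with the prenyl group between two oxygens.
- For: the prenyl position is fixed by construction, with no competition between C- and O-alkylation and no over-alkylation. On this point the alternative is clearly stronger than the chosen route, whose last step is a phenoxide alkylation.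
- Against: it builds from scratch a ring that can be bought, and A4 and A5 each need their own multistep preparation. A3 still lacks the acyl group, the bridge and ring A. Acylating a ring that already carries a prenyl group under Lewis acid invites cyclisation of the alkene onto the flanking phenol, so the usual order of acyl before prenyl is inverted at a cost. The silyl ethers must also be removed.
- Comparison: the route is longer by several steps. The chosen route accepts a less controlled prenylation on its most advanced intermediate, which is a real price, but at that stage only one ring carbon is free and everything before it is short.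

Alternative 3: Ring A is cut at C4–C5 and O1–C2. The enol ether A8 supplies C5, C6 and O1 with the methyl and ethyl groups, and the malonyl dichloride A7 supplies C2, C3 and C4 together with the bridge and ring B. A7, directly or after 1,2-elimination to its ketene form, acylates the enol ether carbon of A8 (C4–C5), and the ketone oxygen then closes onto the second acyl chloride (O1–C2) to give A6.
- For: two ring bonds form in one operation without strong base, the ketone partner is symmetrical, and this is the classical way to 3-substituted 4-hydroxypyran-2-ones, so it is better precedented than an enol ester Claisen closure. A6 already carries the acyl group.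
- Against: A7 must be made by chlorinating a malonic acid in the presence of an electron-rich tribenzyloxy ring, of benzyl ethers ortho to a ketone (which acid cleaves easily through chelation) and of the α-stereocentre. The chiral ketone then has to survive malonate formation, hydrolysis, chlorination and an acid-releasing annulation.
- Comparison: this alternative is stronger in the precedent for the ring-forming step and about equal in step count. The chosen route offers a stereocentre introduced only after every strongly basic or acid-chloride-forming step, and a ring-closing substrate that is a neutral, storable enol ester and not a moisture-sensitive bis(acid chloride).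

Key step: step 6

Assumption: compounds 1, 3, 9 and 15 are bought; 9 is used as the racemate because its stereocentre becomes sp2 in step 5, and 15 is taken in high enantiomeric purity.

## Route

Step 1
Reactants: 1 2,4,6-trihydroxybenzaldehyde
Product: 2 2,4,6-tris(benzyloxy)benzaldehyde
Conditions: BnBr (3.5 equiv), K2CO3 (4 equiv), DMF, rt → 60 °C
Reagents that add atoms: benzyl bromide, BrCc1ccccc1
Why: Williamson ether synthesis on the three phenoxides; the formyl group lowers the carbon nucleophilicity of the ring so that C-benzylation should stay minor, and gentle heating brings in the two hydrogen-bonded ortho hydroxyls.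

Step 2
Reactants: 2 2,4,6-tris(benzyloxy)benzaldehyde; 3 Meldrum's acid (2,2-dimethyl-1,3-dioxane-4,6-dione)
Product: 5 2,2-dimethyl-5-[2,4,6-tris(benzyloxy)benzyl]-1,3-dioxane-4,6-dione, via arylidene Meldrum's acid 4 (not isolated)
Conditions: Hantzsch ester (1.1 equiv), L-proline (20 mol %), EtOH/CH2Cl2, rt
Reagents that add atoms: none
Why: Knoevenagel condensation followed in the same flask by conjugate transfer hydrogenation from the Hantzsch ester (organocatalytic reductive alkylation); proline activates the hindered, electron-rich aldehyde as an iminium ion, the strongly electrophilic alkylidene 4 accepts hydride readily, and no H2 or metal is used, so the benzyl ethers are untouched.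

Step 3
Reactants: 5 2,2-dimethyl-5-[2,4,6-tris(benzyloxy)benzyl]-1,3-dioxane-4,6-dione
Product: 7 3-[2,4,6-tris(benzyloxy)phenyl]propanoic acid, via arylmethylmalonic acid 6 (not isolated)
Conditions: pyridine/H2O (10:1), 100 °C; then dilute HCl
Reagents that add atoms: water, O
Why: Hydrolytic opening of the cyclic acylal with loss of acetone, then thermal decarboxylation of the malonic acid 6; the weakly basic medium leaves the benzyl ethers intact.

Step 4
Reactants: 7 3-[2,4,6-tris(benzyloxy)phenyl]propanoic acid
Product: 8 3-[2,4,6-tris(benzyloxy)phenyl]propanoyl chloride
Conditions: 1-chloro-N,N,2-trimethylprop-1-en-1-amine (1.1 equiv), CH2Cl2, 0 °C → rt; used crude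
Reagents that add atoms: 1-chloro-N,N,2-trimethylprop-1-en-1-amine (Ghosez's reagent), CC(C)=C(Cl)N(C)C
Why: Acid chloride formation under neutral conditions; neither HCl nor a Vilsmeier-type formylating species is formed, both of which could attack the trialkoxyarene, and the ring cannot close onto the acyl chloride because both ortho positions are blocked.

Step 5
Reactants: 9 methyl 2-methyl-3-oxopentanoate; 8 3-[2,4,6-tris(benzyloxy)phenyl]propanoyl chloride
Product: 11 methyl (Z)-2-methyl-3-{[3-(2,4,6-tris(benzyloxy)phenyl)propanoyl]oxy}pent-2-enoate, via sodium enolate 10 (not isolated)
Conditions: 9 (1.25 equiv), NaH (1.2 equiv), THF, 0 °C; then 8, −20 °C → rt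
Reagents that add atoms: none
Why: O-Acylation of a chelated sodium enolate; in THF the sodium ion bridges the enolate oxygen and the ester carbonyl of 10, which holds the two groups cis and should give the Z enol ester, while the hard acyl chloride and the α-methyl group (C-acylation would create a quaternary carbon) direct the attack to oxygen.

Step 6
Reactants: 11 methyl (Z)-2-methyl-3-{[3-(2,4,6-tris(benzyloxy)phenyl)propanoyl]oxy}pent-2-enoate
Product: 13 6-ethyl-4-hydroxy-5-methyl-3-[2,4,6-tris(benzyloxy)benzyl]pyran-2-one, via lithium pyran-4-olate 12 (not isolated)
Conditions: LiN(SiMe3)2 (2.5 equiv), THF (0.02 M, slow addition of 11 to the base), −78 °C → 0 °C; then 1 M HCl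
Reagents that add atoms: none
Why: Intramolecular Claisen (Dieckmann) condensation: LiN(SiMe3)2 removes a proton from the CH2 next to the acyloxy carbonyl of 11, the ester enolate adds to the methyl ester carbonyl held cis to it across the double bond, LiOMe is lost, and the pyran-2,4-dione is deprotonated at once by the second equivalent of base to the pyran-4-olate 12, which acid converts to 13. The closest known reaction type is the base-induced closure of O-acyl salicylate esters to 4-hydroxycoumarins and of N-acyl enamino esters to 4-hydroxy-2-pyridones, of which this is the monocyclic oxygen analogue. Ring A is closed at C3–C4 in a 6-(enolexo)-exo-trig mode, which is favoured. No stereocentre is formed and none is present in the substrate. The selectivity needed is carbon acylation ahead of E1cB fragmentation of the enolate into an arylmethylketene and the enolate of 9; the Z geometry keeps the ester carbonyl within bonding distance of the enolate carbon and the low temperature slows the fragmentation. Deprotonation at the ethyl CH2 of the enoate would give a dienolate that can reach the acyl carbon only through a four-membered ring, and under the equilibrating amide/amine conditions it should revert. Slow addition to excess base at high dilution suppresses intermolecular condensation, the bulky amide should not attack the activated acyl group, and formation of the stabilised anion 12 makes the closure irreversible.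

Step 7
Reactants: 13 6-ethyl-4-hydroxy-5-methyl-3-[2,4,6-tris(benzyloxy)benzyl]pyran-2-one
Product: 14 6-ethyl-4-hydroxy-5-methyl-3-(2,4,6-trihydroxybenzyl)pyran-2-one
Conditions: H2 (1 atm), Pd/C (10% Pd on carbon), EtOAc/MeOH, rt
Reagents that add atoms: none
Why: Catalytic hydrogenolysis of three aryl benzyl ethers; the tetrasubstituted C5=C6 bond of the pyranone and the bridging CH2 are not expected to react at atmospheric pressure, and no acid or base is present.

Step 8
Reactants: 15 (S)-2-methylbutanoic acid
Product: 16 (S)-2-methylbutanoyl chloride
Conditions: (COCl)2 (1.0 equiv), DMF (cat.), CH2Cl2, 0 °C → rt; short-path distillation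
Reagents that add atoms: oxalyl chloride, ClC(=O)C(=O)Cl
Why: Standard acid chloride formation through the chloroiminium intermediate; no base is present, so the ketene pathway that would racemise the α-carbon is closed and the (S) configuration should be carried over unchanged.

Step 9
Reactants: 14 6-ethyl-4-hydroxy-5-methyl-3-(2,4,6-trihydroxybenzyl)pyran-2-one; 16 (S)-2-methylbutanoyl chloride
Product: 17 6-ethyl-4-hydroxy-5-methyl-3-{2,4,6-trihydroxy-3-[(2S)-2-methylbutanoyl]benzyl}pyran-2-one
Conditions: 16 (1.1 equiv), AlCl3 (5 equiv), CH2Cl2/MeNO2, 0 °C → rt; then ice/1 M HCl
Reagents that add atoms: none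
Why: Friedel–Crafts acylation (O-acylation followed by Fries shift may contribute); C3' and C5' of 14 are equivalent, the chelated ketone deactivates the product against a second acylation, and C3 and C5 of the pyranone are both substituted, so only one C-acyl product is possible. The stereocentre comes unchanged from 16, and the low temperature is chosen to avoid enolisation of the aluminium-bound ketone.

Step 10
Reactants: 17 6-ethyl-4-hydroxy-5-methyl-3-{2,4,6-trihydroxy-3-[(2S)-2-methylbutanoyl]benzyl}pyran-2-one
Product: 18 6-ethyl-4-hydroxy-5-methyl-3-{2,4,6-trihydroxy-3-[(2S)-2-methylbutanoyl]-5-(3-methylbut-2-enyl)benzyl}pyran-2-one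
Conditions: prenyl bromide (1.05 equiv), 10% aq. KOH, 0 °C; then dilute HCl
Reagents that add atoms: prenyl bromide (1-bromo-3-methylbut-2-ene), CC(C)=CCBr
Why: C-Alkylation of an acylphloroglucinol phenoxide by an allylic halide in water, where hydrogen bonding to the oxygens favours attack through carbon; C3' is the only unsubstituted ring carbon and the pyranone oxyanion is a much weaker nucleophile. In the anion the ketone is part of a vinylogous carboxylate, which should protect the α-stereocentre from enolisation in cold alkali.

## Compound list

1 | 2,4,6-trihydroxybenzaldehyde | O=Cc1c(O)cc(O)cc1O | starting material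
2 | 2,4,6-tris(benzyloxy)benzaldehyde | O=Cc1c(OCc2ccccc2)cc(OCc3ccccc3)cc1OCc4ccccc4 | intermediate
3 | Meldrum's acid (2,2-dimethyl-1,3-dioxane-4,6-dione) | CC1(C)OC(=O)CC(=O)O1 | starting material
4 | 2,2-dimethyl-5-[2,4,6-tris(benzyloxy)benzylidene]-1,3-dioxane-4,6-dione | CC1(C)OC(=O)C(=Cc2c(OCc3ccccc3)cc(OCc4ccccc4)cc2OCc5ccccc5)C(=O)O1 | intermediate (not isolated)
5 | 2,2-dimethyl-5-[2,4,6-tris(benzyloxy)benzyl]-1,3-dioxane-4,6-dione | CC1(C)OC(=O)C(Cc2c(OCc3ccccc3)cc(OCc4ccccc4)cc2OCc5ccccc5)C(=O)O1 | intermediate
6 | 2-[2,4,6-tris(benzyloxy)benzyl]malonic acid | OC(=O)C(Cc1c(OCc2ccccc2)cc(OCc3ccccc3)cc1OCc4ccccc4)C(=O)O | intermediate (not isolated)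
7 | 3-[2,4,6-tris(benzyloxy)phenyl]propanoic acid | OC(=O)CCc1c(OCc2ccccc2)cc(OCc3ccccc3)cc1OCc4ccccc4 | intermediate
8 | 3-[2,4,6-tris(benzyloxy)phenyl]propanoyl chloride | ClC(=O)CCc1c(OCc2ccccc2)cc(OCc3ccccc3)cc1OCc4ccccc4 | intermediate
9 | methyl 2-methyl-3-oxopentanoate (racemic) | CCC(=O)C(C)C(=O)OC | starting material
10 | sodium (2Z)-1-methoxy-2-methyl-1-oxopent-2-en-3-olate | COC(=O)/C(C)=C(/CC)[O-].[Na+] | intermediate (not isolated)
11 | methyl (Z)-2-methyl-3-{[3-(2,4,6-tris(benzyloxy)phenyl)propanoyl]oxy}pent-2-enoate | COC(=O)/C(C)=C(/CC)OC(=O)CCc1c(OCc2ccccc2)cc(OCc3ccccc3)cc1OCc4ccccc4 | intermediate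
12 | lithium 6-ethyl-5-methyl-2-oxo-3-[2,4,6-tris(benzyloxy)benzyl]-2H-pyran-4-olate | CCc1oc(=O)c(Cc2c(OCc3ccccc3)cc(OCc4ccccc4)cc2OCc5ccccc5)c([O-])c1C.[Li+] | intermediate (not isolated)
13 | 6-ethyl-4-hydroxy-5-methyl-3-[2,4,6-tris(benzyloxy)benzyl]pyran-2-one | CCc1oc(=O)c(Cc2c(OCc3ccccc3)cc(OCc4ccccc4)cc2OCc5ccccc5)c(O)c1C | intermediate
14 | 6-ethyl-4-hydroxy-5-methyl-3-(2,4,6-trihydroxybenzyl)pyran-2-one | CCc1oc(=O)c(Cc2c(O)cc(O)cc2O)c(O)c1C | intermediate
15 | (S)-2-methylbutanoic acid | CC[C@H](C)C(=O)O | starting material
16 | (S)-2-methylbutanoyl chloride | CC[C@H](C)C(=O)Cl | intermediate
17 | 6-ethyl-4-hydroxy-5-methyl-3-{2,4,6-trihydroxy-3-[(2S)-2-methylbutanoyl]benzyl}pyran-2-one | CCc1oc(=O)c(Cc2c(O)cc(O)c(C(=O)[C@@H](C)CC)c2O)c(O)c1C | intermediate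
18 | 6-ethyl-4-hydroxy-5-methyl-3-{2,4,6-trihydroxy-3-[(2S)-2-methylbutanoyl]-5-(3-methylbut-2-enyl)benzyl}pyran-2-one | CCc1oc(=O)c(Cc2c(O)c(CC=C(C)C)c(O)c(C(=O)[C@@H](C)CC)c2O)c(O)c1C | target

## Step count and least certain steps

Total: 10 steps. Longest linear sequence: 9 steps (steps 1 to 7, 9 and 10, from 1 to 18); step 8 is a one-step side branch.

**Step 6 (key step).** The ester enolate may fragment by E1cB cleavage of the acyl–oxygen bond into a ketene and the enolate of 9 before the carbon–carbon bond forms; the keto ester enolate is a good leaving group. Condensation between two molecules, or attack of the amide base at the activated acyl group, would also consume material. The fallback builds the pyranone without the aryl unit and joins the two afterwards. Methyl 3-oxopentanoate is converted to its dianion (NaH, then n-BuLi, THF, 0 °C) and acylated at C4 with N-methoxy-N-methylpropanamide to give methyl 4-methyl-3,5-dioxoheptanoate F1. DBU in hot toluene lactonises this to 6-ethyl-4-hydroxy-5-methylpyran-2-one F2. Aldehyde 2, Hantzsch ester and L-proline then condense with F2, and the alkylidene intermediate 6-ethyl-5-methyl-3-[2,4,6-tris(benzyloxy)benzylidene]pyran-2,4-dione F3 is reduced in the flask. This fallback sets out from aldehyde 2 and returns to the route at 13.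

**Step 5.** Acylation may take place at carbon, or the chelate may loosen so that the acyl group ends up trans to the ester; the E isomer cannot close. The fallback separates the control of geometry from the acylation. Keto ester 9 is converted with NaH and Me3SiCl in THF to methyl (Z)-2-methyl-3-(trimethylsilyloxy)pent-2-enoate F4; silylation of the chelated enolate can occur only on oxygen. F4 is then acylated with 8 under CuCl mediation, an O-acylation of silyl enol ethers by acyl chlorides that is expected to keep the enol geometry. The fallback sets out from 9 and returns at 11.

**Step 9.** The configuration may erode through enolisation of the aluminium-bound ketone or through ketene formation from the acylium ion. The Lewis acid may also cleave the methylene bridge by a retro-Friedel–Crafts process, or promote cyclodehydration between a phenol and the pyranone hydroxyl. The fallback acylates before deprotection and without a metal Lewis acid. Tribenzyl ether 13 is treated with acid 15 and (CF3CO)2O in CH2Cl2 at 0 °C (mixed anhydride acylation of a trialkoxyarene, with any O-acyl pyranone ester cleaved on aqueous NaHCO3 work-up). This gives 6-ethyl-4-hydroxy-5-methyl-3-{2,4,6-tris(benzyloxy)-3-[(2S)-2-methylbutanoyl]benzyl}pyran-2-one F5, which is hydrogenolysed over Pd/C. The fallback sets out from 13 and returns at 17.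

**Step 10.** Alkylation may continue to a geminal, dearomatised product at an already substituted ring carbon, may take place on a phenol or pyranone oxygen, or the alkali may open the lactone or scramble the methylene bridge. The fallback replaces phenoxide alkylation by acid-mediated electrophilic substitution: 17 is treated with 2-methylbut-3-en-2-ol and BF3·OEt2 in dioxane at rt. O-Alkylation is reversible under these conditions and the dimethylallyl cation attacks the only free ring carbon, at the known cost of some chroman formation. The fallback sets out from 17 and ends at 18, and it makes no new compound (F0).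

## Further compounds

F1 | step 6 | methyl 4-methyl-3,5-dioxoheptanoate | CCC(=O)C(C)C(=O)CC(=O)OC
F2 | step 6 | 6-ethyl-4-hydroxy-5-methylpyran-2-one | CCc1oc(=O)cc(O)c1C
F3 | step 6 | 6-ethyl-5-methyl-3-[2,4,6-tris(benzyloxy)benzylidene]pyran-2,4-dione | CCC1=C(C)C(=O)C(=Cc2c(OCc3ccccc3)cc(OCc4ccccc4)cc2OCc5ccccc5)C(=O)O1
F4 | step 5 | methyl (Z)-2-methyl-3-(trimethylsilyloxy)pent-2-enoate | COC(=O)/C(C)=C(/CC)O[Si](C)(C)C
F5 | step 9 | 6-ethyl-4-hydroxy-5-methyl-3-{2,4,6-tris(benzyloxy)-3-[(2S)-2-methylbutanoyl]benzyl}pyran-2-one | CCc1oc(=O)c(Cc2c(OCc3ccccc3)cc(OCc4ccccc4)c(C(=O)[C@@H](C)CC)c2OCc5ccccc5)c(O)c1C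
F0 | step 10 | none | none
A1 | alternative 1 | (S)-1-(2-hydroxy-4,6-dimethoxyphenyl)-2-methylbutan-1-one | COc1cc(O)c(C(=O)[C@@H](C)CC)c(OC)c1
A2 | alternative 1 | 3,5-dimethoxy-2-(trimethylsilyl)phenyl trifluoromethanesulfonate | COc1cc(OC)c([Si](C)(C)C)c(OS(=O)(=O)C(F)(F)F)c1
A3 | alternative 2 | 2-(3-methylbut-2-enyl)-3,5-bis(triisopropylsiloxy)phenol | CC(C)=CCc1c(O)cc(O[Si](C(C)C)(C(C)C)C(C)C)cc1O[Si](C(C)C)(C(C)C)C(C)C
A4 | alternative 2 | 3-(triisopropylsiloxy)cyclobut-2-en-1-one | O=C1CC(O[Si](C(C)C)(C(C)C)C(C)C)=C1
A5 | alternative 2 | triisopropyl[(5-methylhex-4-en-1-yn-1-yl)oxy]silane | CC(C)=CCC#CO[Si](C(C)C)(C(C)C)C(C)C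
A6 | alternative 3 | 6-ethyl-4-hydroxy-5-methyl-3-{2,4,6-tris(benzyloxy)-3-[(2S)-2-methylbutanoyl]benzyl}pyran-2-one | CCc1oc(=O)c(Cc2c(OCc3ccccc3)cc(OCc4ccccc4)c(C(=O)[C@@H](C)CC)c2OCc5ccccc5)c(O)c1C
A7 | alternative 3 | 2-{2,4,6-tris(benzyloxy)-3-[(2S)-2-methylbutanoyl]benzyl}malonyl dichloride | CC[C@H](C)C(=O)c1c(OCc2ccccc2)cc(OCc3ccccc3)c(CC(C(=O)Cl)C(=O)Cl)c1OCc4ccccc4
A8 | alternative 3 | 3-(trimethylsilyloxy)pent-2-ene | CC=C(CC)O[Si](C)(C)C
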